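**Remark (assumption on the chemistry):** the target is read as 19-acetoxy-2α,7α-dihydroxy-14,15-dinorlabd-8(17)-en-13-one of the normal labdane series. Labdane numbering is used for all intermediates (ring A = C1–C5, C10; ring B = C5–C10; C17 on C8; C18 (α) and C19 (β) on C4; C20 on C10; side chain C11–C12–C13(=O)–C16), and β is the face of the C20 methyl.

## Retrosynthetic overview

- Ring B is bought as (R)-carvone (C5 stereocentre, C17 methyl, C9 carbonyl); its α′ carbon is alkylated twice (CH3, then allyl) to give quaternary C10 with the C1 arm trans to the C5 arm.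
- Ring A is closed last through the C2–C3 bond: an iron-hydride (HAT) radical cyclisation of a C1=C2 silyl enol ether onto the C3=C4–C19HO enal made from the isopropenyl group; C4 is then quaternised by enolate methylation (4α-CH3, 4β-CHO → CH2OAc).
- Enabling feature: in ring A the oxygen-bearing C2 lies 1,3 to quaternary C4, whose C19 arm is oxygenated (pattern C2(O)–C3–C4–C19=O). C2 can therefore be an α-oxy radical and C3=C4–C19=O its Giese acceptor, and the carvone isopropenyl group supplies exactly C3, C4 and C19.
- Ring B end game on the carvone enone: 1,2-addition of the C11–C13/C16 chain to C9, palladium/formate hydrogenolysis (9α-H, 7-ene), α-epoxidation and titanocene isomerisation to the 7α-hydroxy-8(17)-ene.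
- Ring order: ring B (carvone) first, ring A in step 6.

Key step: step 6

## Route

Step 1
Reactants: 1 (R)-(−)-carvone
Product: 2 trans-6-methylcarvone (new methyl = C20 on C10, anti to the isopropenyl group; minor cis epimer carried along)
Conditions: LiN(iPr)2 (LDA), THF, −78 °C; MeI, −78 → 0 °C
Reagents that add atoms: iodomethane, CI
Why: Kinetic α′-deprotonation of the cross-conjugated enone and SN2 methylation of the lithium enolate (enolate alkylation); the new centre is re-enolised in step 2, so its configuration does not matter.

Step 2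
Reactants: 2 trans-6-methylcarvone
Product: 3 6-allyl-6-methylcarvone (allyl anti, methyl syn to the isopropenyl group)
Conditions: LiN(iPr)2 (LDA), THF, −78 °C; allyl bromide, DMPU, −78 → 0 °C
Reagents that add atoms: allyl bromide, C=CCBr
Why: A second enolate alkylation at the same carbon creates quaternary C10, the allyl group entering the enolate face anti to the adjacent C5 isopropenyl group, so the future C1 arm is trans and the C20 methyl cis to the C4 arm (diastereoselective α-alkylation of a cyclohexenone enolate).

Step 3
Reactants: 3 6-allyl-6-methylcarvone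
Product: 5 enal (isopropenyl CH3 oxidised to the C19 aldehyde), via allylic alcohol 4 (not isolated)
Conditions: SeO2, 1,4-dioxane, 90 °C
Reagents that add atoms: selenium dioxide, O=[Se]=O
Why: Allylic oxidation by SeO2 (ene reaction, [2,3]-shift, then oxidation of the allylic alcohol) should attack the methyl of the electron-rich 1,1-disubstituted alkene in preference to the tertiary C5–H, the electron-poor enone alkene and the monosubstituted allyl group; no stereocentre is formed.

Step 4
Reactants: 5 enal
Product: 7 keto dialdehyde (C2 aldehyde on C10–CH2 and C19 enal on C5), via vicinal diol 6 (not isolated)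
Conditions: OsO4 (cat.), NaIO4, 2,6-lutidine, 1,4-dioxane/H2O, 20 °C
Reagents that add atoms: osmium tetroxide, O=[Os](=O)(=O)=O (catalytic; its oxygen is replenished by sodium periodate, [Na+].[O-]I(=O)(=O)=O)
Why: Lemieux–Johnson cleavage, in which OsO4 should dihydroxylate only the electron-rich allyl alkene (the enone and enal C=C bonds are deactivated) and periodate cleaves the diol to the C2 aldehyde.

Step 5
Reactants: 7 keto dialdehyde
Product: 8 tert-butyldimethylsilyl enol ether of the C2 aldehyde (C1=C2, E/Z mixture)
Conditions: TBSOTf, Et3N, CH2Cl2, −78 °C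
Reagents that add atoms: tert-butyldimethylsilyl triflate, CC(C)(C)[Si](C)(C)OS(=O)(=O)C(F)(F)F
Why: Soft enolisation and O-silylation of the only aldehyde that has α-hydrogens (the enal has none, the ring ketone only γ-hydrogens), run cold with excess amine to suppress Mukaiyama-type self-condensation; the double-bond geometry is irrelevant for the radical step.

Step 6
Reactants: 8 silyl enol ether
Product: 9 trans-fused bicyclic enone (2α-OTBS; C4 bearing H and the C19 aldehyde as an epimer mixture; 5α-H; 10β-CH3; 8-CH3; 7-ene; 9-oxo)
Conditions: Fe(acac)3 (substoichiometric), PhSiH3, EtOH/HOCH2CH2OH, 60 °C, high dilution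
Reagents that add atoms: none
Why: An iron hydride formed from Fe(acac)3 and PhSiH3 transfers a hydrogen atom to C1 of the electron-rich silyl enol ether, and the resulting α-silyloxy radical at C2 adds to the unsubstituted terminus C3 of the α-substituted acrolein; the α-formyl radical at C4 is then reduced by divalent iron to the enolate and protonated by ethanol. The closest known reaction type is the iron-hydride (HAT) reductive coupling of donor olefins, silyl enol ethers included, with conjugated carbonyl acceptors (Giese addition), used here intramolecularly. Ring A closes in the 6-endo-trig mode with respect to the C3=C4 bond, which polarity (nucleophilic α-oxy radical, electrophilic β-carbon) and the fully substituted C4 favour over 5-exo attack. The trans ring fusion is carried in from ring B (C5–C4 and C10–C1 arms trans); the new C2 centre is set in a chair transition state that places the silyloxy group equatorial (α), away from the syn-axial C20 methyl; and C4 remains an epimerisable CH(CHO) centre that step 7 fixes. The step needs chemoselective hydrogen-atom transfer to the enol ether (the enone and enal alkenes are electron-poor and act only as acceptors) and closure onto C3 instead of C7 of the ring B enone, which the unhindered terminal CH2 and the strain of the alternative bridged ring should secure.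

Step 7
Reactants: 9 bicyclic aldehyde
Product: 10 4α-methyl-4β-formyl compound (quaternary C4)
Conditions: KOtBu, MeI, THF, −20 → 0 °C
Reagents that add atoms: iodomethane, CI
Why: α-Alkylation of the aldehyde enolate (the most acidic C–H in the molecule), in which MeI should attack the exocyclic enolate from the equatorial α face because the axial β face is blocked by the syn-axial C20 methyl, giving 4α-CH3/4β-CHO (the facial preference known for C4 enolates of 10-methyl-trans-decalins).

Step 8
Reactants: 10 quaternary aldehyde
Product: 11 19-alcohol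
Conditions: NaBH4, EtOH/CH2Cl2, −78 → −20 °C
Reagents that add atoms: none
Why: Chemoselective borohydride reduction of the aldehyde at low temperature, where the hindered conjugated C9 ketone should not react.

Step 9
Reactants: 11 19-alcohol; 12 2-(2-bromoethyl)-2-methyl-1,3-dioxolane
Product: 14 9β,19-diol carrying the 9α side chain (C13 ketone as dioxolane), via dioxolanylethylmagnesium bromide 13 (not isolated)
Conditions: 12, Mg, THF, 25 °C; CeCl3, THF, −78 °C; then 11, −78 → −40 °C; aq. NH4Cl
Reagents that add atoms: none
Why: Organocerium 1,2-addition to the hindered enone, which cannot enolise towards C10, with attack from the α face anti to the axial C20 methyl giving 9α-alkyl/9β-OH; one equivalent of reagent is consumed by the free 19-OH.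

Step 10
Reactants: 14 9β,19-diol
Product: 15 19-acetate (tertiary 9β-OH free)
Conditions: Ac2O, pyridine, CH2Cl2, 0 → 20 °C
Reagents that add atoms: acetic anhydride, CC(=O)OC(C)=O
Why: Acylation selective for the primary alcohol, the tertiary allylic alcohol being inert under these conditions.

Step 11
Reactants: 15 19-acetate
Product: 16 9β-methyl carbonate
Conditions: KN(SiMe3)2, THF, −78 °C; ClCO2Me, −78 → 0 °C
Reagents that add atoms: methyl chloroformate, COC(=O)Cl
Why: O-Acylation of the potassium tertiary alkoxide, which forms much faster than any ester enolate, to give the allylic carbonate needed for ionisation.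

Step 12
Reactants: 16 allylic carbonate
Product: 17 19-acetoxy-2α-(tert-butyldimethylsilyloxy)-14,15-dinorlabd-7-en-13-one ethylene ketal (9α-H, 9β side chain)
Conditions: Pd(OAc)2 (cat.), PBu3, HCO2H, Et3N, 1,4-dioxane, 80 °C
Reagents that add atoms: none
Why: Palladium-catalysed formate hydrogenolysis of an allylic carbonate: zerovalent palladium ionises the 9β-carbonate with inversion (Tsuji–Trost-type) and the palladium formate delivers hydride to the more substituted allyl terminus C9 on the palladium (α) face, which should give 9α-H and the less substituted 7-ene.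

Step 13
Reactants: 17 7-ene
Product: 18 7α,8α-epoxide
Conditions: mCPBA, NaHCO3, CH2Cl2, 0 °C
Reagents that add atoms: 3-chloroperoxybenzoic acid, OOC(=O)c1cccc(Cl)c1
Why: Prilezhaev epoxidation of the only alkene, expected from the α face opposite the axial C20 methyl.

Step 14
Reactants: 18 7α,8α-epoxide
Product: 19 19-acetoxy-7α-hydroxy-2α-(tert-butyldimethylsilyloxy)-14,15-dinorlabd-8(17)-en-13-one ethylene ketal
Conditions: Cp2TiCl2, Mn dust, anhydrous THF, 25 °C; then 18; cold dilute HCl work-up
Reagents that add atoms: none
Why: Cp2TiCl (trivalent titanium) should open the epoxide homolytically at the tertiary C8–O bond, keeping the 7α-oxygen, and a second equivalent removes a hydrogen from the unhindered C17 methyl (β-hydride elimination) to give the exocyclic alkene (titanocene-mediated epoxide to allylic alcohol isomerisation, tolerant of the acetate).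

Step 15
Reactants: 19 protected allylic alcohol
Product: 20 target, 19-acetoxy-2α,7α-dihydroxy-14,15-dinorlabd-8(17)-en-13-one
Conditions: 1 M HCl, THF, 20 °C
Reagents that add atoms: water, O
Why: Acid hydrolysis of the dioxolane and of the secondary silyl ether, under which the acetate and the allylic alcohol should survive.

## Compound list

1 | (R)-(−)-carvone, (5R)-2-methyl-5-(prop-1-en-2-yl)cyclohex-2-en-1-one | CC1=CC[C@@H](C(C)=C)CC1=O | starting material
2 | trans-6-methylcarvone (6-methyl anti to isopropenyl) | CC1=CC[C@@H](C(C)=C)[C@H](C)C1=O | intermediate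
3 | 6-allyl-6-methylcarvone (allyl anti, methyl syn to isopropenyl) | CC1=CC[C@@H](C(C)=C)[C@](C)(CC=C)C1=O | intermediate
4 | allylic alcohol of 3 (isopropenyl CH3 → CH2OH) | CC1=CC[C@@H](C(=C)CO)[C@](C)(CC=C)C1=O | intermediate
5 | enal (isopropenyl CH3 → CHO, C19) | CC1=CC[C@@H](C(=C)C=O)[C@](C)(CC=C)C1=O | intermediate
6 | vicinal diol from the allyl group of 5 (epimers at the carbinol) | CC1=CC[C@@H](C(=C)C=O)[C@](C)(CC(O)CO)C1=O | intermediate
7 | keto dialdehyde (C2 aldehyde and C19 enal) | CC1=CC[C@@H](C(=C)C=O)[C@](C)(CC=O)C1=O | intermediate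
8 | tert-butyldimethylsilyl enol ether of the C2 aldehyde (E/Z mixture) | CC1=CC[C@@H](C(=C)C=O)[C@](C)(C=CO[Si](C)(C)C(C)(C)C)C1=O | intermediate
9 | trans-fused bicyclic enone, 2α-OTBS, 4-CHO (C4 epimers), 7-en-9-one | CC1=CC[C@H]2C(C=O)C[C@H](O[Si](C)(C)C(C)(C)C)C[C@]2(C)C1=O | intermediate
10 | 4α-methyl-4β-formyl bicyclic enone | CC1=CC[C@H]2[C@@](C)(C=O)C[C@H](O[Si](C)(C)C(C)(C)C)C[C@]2(C)C1=O | intermediate
11 | 19-alcohol | CC1=CC[C@H]2[C@@](C)(CO)C[C@H](O[Si](C)(C)C(C)(C)C)C[C@]2(C)C1=O | intermediate
12 | 2-(2-bromoethyl)-2-methyl-1,3-dioxolane | BrCCC1(C)OCCO1 | starting material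
13 | 2-(2-methyl-1,3-dioxolan-2-yl)ethylmagnesium bromide | Br[Mg]CCC1(C)OCCO1 | intermediate
14 | 9β,19-diol with 9α side chain (13-ketone as dioxolane) | CC1=CC[C@H]2[C@@](C)(CO)C[C@H](O[Si](C)(C)C(C)(C)C)C[C@]2(C)[C@]1(O)CCC3(C)OCCO3 | intermediate
15 | 19-acetate of 14 | CC1=CC[C@H]2[C@@](C)(COC(C)=O)C[C@H](O[Si](C)(C)C(C)(C)C)C[C@]2(C)[C@]1(O)CCC3(C)OCCO3 | intermediate
16 | 9β-methyl carbonate of 15 | CC1=CC[C@H]2[C@@](C)(COC(C)=O)C[C@H](O[Si](C)(C)C(C)(C)C)C[C@]2(C)[C@]1(OC(=O)OC)CCC3(C)OCCO3 | intermediate
17 | 19-acetoxy-2α-TBSO-14,15-dinorlabd-7-en-13-one ethylene ketal | CC1=CC[C@H]2[C@@](C)(COC(C)=O)C[C@H](O[Si](C)(C)C(C)(C)C)C[C@]2(C)[C@H]1CCC3(C)OCCO3 | intermediate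
18 | 7α,8α-epoxide of 17 | C[C@@]12O[C@@H]1C[C@H]3[C@@](C)(COC(C)=O)C[C@H](O[Si](C)(C)C(C)(C)C)C[C@]3(C)[C@H]2CCC4(C)OCCO4 | intermediate
19 | 19-acetoxy-7α-hydroxy-2α-TBSO-14,15-dinorlabd-8(17)-en-13-one ethylene ketal | C=C1[C@H](O)C[C@H]2[C@@](C)(COC(C)=O)C[C@H](O[Si](C)(C)C(C)(C)C)C[C@]2(C)[C@H]1CCC3(C)OCCO3 | intermediate
20 | 19-acetoxy-2α,7α-dihydroxy-14,15-dinorlabd-8(17)-en-13-one (CNP0139304.2) | C=C1[C@H](O)C[C@H]2[C@@](C)(COC(C)=O)C[C@H](O)C[C@]2(C)[C@H]1CCC(C)=O | target

## Step count and risks

Total step count: 15. Longest linear sequence: 15 steps from (R)-carvone (compound 12 is bought).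

**Step 6 (key step).** The hydrogen-atom transfer to the enol ether may be inefficient, the silyl enol ether may be solvolysed in the protic medium, or the aldehyde may be reduced by the silane. The same C2–C3 bond would then be made by electron-transfer umpolung of the enal instead of radical generation at C2. The fallback sets out from the keto dialdehyde 7, before step 5. Cp2TiCl (trivalent titanium, from Cp2TiCl2 and Mn dust, THF, slow addition at high dilution) should reduce the conjugated aldehyde selectively and join its β-carbon C3 to the C2 aldehyde carbon (titanocene-mediated reductive coupling of a conjugated alkenal with an aldehyde, 6-exo-trig, titanoxy group equatorial). This would give the 2α-hydroxy aldehyde F1. Silylation (TBSCl, imidazole, DMF) then gives 9, where the route is rejoined.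

**Step 12.** Hydride may be delivered to the wrong allyl terminus (8(9)-ene), β-hydride elimination may give dienes, or facial selectivity may already be poor in the addition of step 9. The fallback does not depend on the configuration of the C9 carbinol and sets out from 15. Pyridinium chlorochromate, C5H5NH[CrO3Cl], effects the oxidative 1,3-transposition (Babler–Dauben oxidation) to the 7-oxo-8-ene F2. Luche reduction (NaBH4, CeCl3) gives the equatorial 7β-allylic alcohol F3. Mitsunobu displacement with 2-nitrobenzenesulfonylhydrazide (PPh3, DEAD, −30 °C) gives, with inversion, the 7α-sulfonylhydrazide F4. On warming this loses the sulfinic acid to give the allylic diazene F5, whose retro-ene loss of dinitrogen delivers hydrogen suprafacially to the α face of C9 and gives 17.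

**Step 14.** Elimination may go towards C9 (endocyclic 8(9)-ene) or the epoxide may be opened reductively. A base-mediated syn-elimination with an aluminium amide would be used instead; as this does not tolerate the acetate, the fallback sets out from 18. K2CO3 in MeOH removes the acetate to give the 19-hydroxy epoxide F6. Diethylaluminium 2,2,6,6-tetramethylpiperidide (Et2Al–TMP, toluene, 0 °C) abstracts a C17 hydrogen syn to the epoxide oxygen and gives the 7α,19-diol F7. Selective acetylation of the primary alcohol (Ac2O, pyridine, 0 °C) leads back to 19.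

Further compounds
F1 | step 6 | 2α-hydroxy bicyclic enone aldehyde (4-CHO, C4 epimers) | CC1=CC[C@H]2C(C=O)C[C@H](O)C[C@]2(C)C1=O
F2 | step 12 | 19-acetoxy-2α-TBSO-14,15-dinorlabd-8-ene-7,13-dione 13-ethylene ketal | CC=1C(=O)C[C@H]2[C@@](C)(COC(C)=O)C[C@H](O[Si](C)(C)C(C)(C)C)C[C@]2(C)C=1CCC3(C)OCCO3
F3 | step 12 | 7β-allylic alcohol from F2 | CC=1[C@@H](O)C[C@H]2[C@@](C)(COC(C)=O)C[C@H](O[Si](C)(C)C(C)(C)C)C[C@]2(C)C=1CCC3(C)OCCO3
F4 | step 12 | 7α-[N-(2-nitrobenzenesulfonyl)hydrazino] compound | CC=1[C@H](N(N)S(=O)(=O)c4ccccc4[N+](=O)[O-])C[C@H]2[C@@](C)(COC(C)=O)C[C@H](O[Si](C)(C)C(C)(C)C)C[C@]2(C)C=1CCC3(C)OCCO3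
F5 | step 12 | 7α-allylic diazene | CC=1[C@H](N=N)C[C@H]2[C@@](C)(COC(C)=O)C[C@H](O[Si](C)(C)C(C)(C)C)C[C@]2(C)C=1CCC3(C)OCCO3
F6 | step 14 | 19-hydroxy 7α,8α-epoxide | C[C@@]12O[C@@H]1C[C@H]3[C@@](C)(CO)C[C@H](O[Si](C)(C)C(C)(C)C)C[C@]3(C)[C@H]2CCC4(C)OCCO4
F7 | step 14 | 7α,19-diol with the 8(17)-ene | C=C1[C@H](O)C[C@H]2[C@@](C)(CO)C[C@H](O[Si](C)(C)C(C)(C)C)C[C@]2(C)[C@H]1CCC3(C)OCCO3
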